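**Retrosynthetic overview**
1. Target 20 ⇐ ester hydrolysis, C-6 methylenation and C-3 ketone reduction of the cis-fused diketone 17.
2. 17 ⇐ ring B closed last by an intramolecular Michael addition of side-chain ketone 16 onto the ring A enone (sets the quaternary C-4a, the cis fusion and, by equilibration, C-5).
3. 16 ⇐ enone aldehyde 9 + alkylzinc 14 (side chain from 5-chloropent-1-yne by carboalumination); 9 ⇐ Stork–Danheiser methyl transposition of vinylogous ester 7.
4. 7 ⇐ key step: amine-catalysed desymmetrising Mukaiyama–Michael addition of the achiral bis(enol ether) 3 to acrolein (first two stereocentres).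
5. 3 ⇐ Birch reductive methylation of 3,5-dimethoxybenzoic acid; ring A comes from the arene, ring B is formed second.

Assumption: the SMILES is taken literally, i.e. a cis-fused decalin, (1R,3S,4aR,5R,8aS) in naphthalene numbering, and the sense of induction of the imidazolidinone in step 2 is assumed (the mirror-image catalyst is used if it proves opposite).

**Step 1**
Reactants: 1 3,5-dimethoxybenzoic acid
Product: 3 3,5-dimethoxy-1-methylcyclohexa-2,5-diene-1-carboxylic acid, via dilithium dianion 2 (not isolated)
Conditions: Li, NH3(l)/THF, −78 °C; MeI, −78 → −33 °C; NH4Cl, then cold aq. HCl to pH 4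
Reagents that add atoms: iodomethane (CI)
Why: Birch reductive alkylation: two-electron reduction of the lithium benzoate gives the cross-conjugated enediolate 2, which is methylated at the carboxyl-bearing carbon; 3 has a mirror plane through C-1 and C-4, so no stereocentre exists yet.

**Step 2**
Reactants: 3 3,5-dimethoxy-1-methylcyclohexa-2,5-diene-1-carboxylic acid; 4 acrolein
Product: 7 (1R,2R)-2-(3,3-dimethoxypropyl)-5-methoxy-1-methyl-3-oxocyclohex-4-ene-1-carboxylic acid, via keto aldehyde 5 (not isolated), via conjugated aldehyde 6 (not isolated)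
Conditions: 4 (1.5 equiv, slow addition), (2S,5S)-5-benzyl-2-tert-butyl-3-methylimidazolidin-4-one (second-generation MacMillan imidazolidinone, 20 mol%, free base), H2O (2 equiv), CH2Cl2, −40 °C; Et3N (0.3 equiv), 0 °C; concentrate; HC(OMe)3, MeOH, PPTS (cat.), 0 °C
Reagents that add atoms: water (O); trimethyl orthoformate (COC(OC)OC)
Why: Proposed new method: an enantiotopic-group-selective, carboxylate-directed Mukaiyama–Michael addition in which the amine and 4 form an iminium ion whose counter-ion is the carboxylate of 3, so that the enol-ether carbon is alkylated inside a contact ion pair on the carboxylate face (side chain cis to CO2H) while the chiral cation distinguishes the two mirror-related enol ethers, setting C-1 and C-2 together as the first stereocentres; water hydrolyses the oxocarbenium ion and the enamine (turnover), Et3N moves the remaining enol ether into conjugation (5 to 6) before the aldehyde is masked as its acetal; the closest known reaction type is the imidazolidinone-catalysed Mukaiyama–Michael addition of silyl enol ethers and silyloxyfurans to enals, which has not been shown as a desymmetrisation of a Birch-derived bis(enol ether).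

**Step 3**
Reactants: 7 (1R,2R)-2-(3,3-dimethoxypropyl)-5-methoxy-1-methyl-3-oxocyclohex-4-ene-1-carboxylic acid
Product: 9 (1R,2S)-1,3-dimethyl-5-oxo-2-(3-oxopropyl)cyclohex-3-ene-1-carboxylic acid, via tertiary carbinol 8 (not isolated)
Conditions: MeLi (3 equiv), THF, −78 → −20 °C; then 1 M HCl, THF, 0 → 20 °C
Reagents that add atoms: methyllithium ([Li]C); water (O)
Why: Stork–Danheiser transposition: MeLi adds 1,2 to the vinylogous-ester carbonyl (lithium carboxylate and acetal are inert), and aqueous acid hydrolyses the enol ether, dehydrates carbinol 8 to the 3-methyl enone and unmasks the aldehyde, leaving C-1 and C-2 untouched (the 2S label is only a change in CIP priorities).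

**Step 4**
Reactants: 10 5-chloropent-1-yne
Product: 12 methyl (2E)-6-chloro-3-methylhex-2-enoate, via alkenylalane 11 (not isolated)
Conditions: Me3Al (2.5 equiv), Cp2ZrCl2 (25 mol%), CH2Cl2, 0 → 20 °C; ClCO2Me, 0 °C; aq. HCl work-up
Reagents that add atoms: trimethylaluminium (C[Al](C)C); methyl chloroformate (COC(=O)Cl)
Why: Negishi zirconium-catalysed carboalumination adds CH3–Al syn across the terminal alkyne, and acylation of alkenylalane 11 with retention gives the (E)-β-methyl enoate, which is the side-chain alkene geometry of the target.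

**Step 5**
Reactants: 12 methyl (2E)-6-chloro-3-methylhex-2-enoate
Product: 13 methyl (2E)-6-iodo-3-methylhex-2-enoate
Conditions: NaI, acetone, reflux
Reagents that add atoms: sodium iodide ([Na+].[I-])
Why: Finkelstein halide exchange (SN2) driven by precipitation of NaCl; the alkene geometry is not affected.

**Step 6**
Reactants: 9 (1R,2S)-1,3-dimethyl-5-oxo-2-(3-oxopropyl)cyclohex-3-ene-1-carboxylic acid; 13 methyl (2E)-6-iodo-3-methylhex-2-enoate
Product: 15 (1R,2S)-2-[(7E)-3-hydroxy-9-methoxy-7-methyl-9-oxonon-7-en-1-yl]-1,3-dimethyl-5-oxocyclohex-3-ene-1-carboxylic acid (both carbinol epimers), via alkylzinc iodide 14 (not isolated)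
Conditions: 13 (2.2 equiv), Zn dust, LiCl, THF, 40 °C; then 9, MgCl2, THF, 0 → 20 °C; aq. NH4Cl/HCl work-up
Reagents that add atoms: none
Why: Knochel zinc insertion followed by MgCl2-promoted 1,2-addition of the functionalised alkylzinc iodide 14 to the aldehyde, chemoselective over the β,β-disubstituted enone and the esters (one equivalent of 14 is consumed by the free CO2H); the new carbinol centre is oxidised away in step 7.

**Step 7**
Reactants: 15 (1R,2S)-2-[(7E)-3-hydroxy-9-methoxy-7-methyl-9-oxonon-7-en-1-yl]-1,3-dimethyl-5-oxocyclohex-3-ene-1-carboxylic acid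
Product: 17 (1R,4aS,5S,8aS)-5-[(3E)-5-methoxy-3-methyl-5-oxopent-3-en-1-yl]-1,4a-dimethyl-3,6-dioxodecahydronaphthalene-1-carboxylic acid, via side-chain ketone 16 (not isolated)
Conditions: Dess–Martin periodinane, CH2Cl2, 0 → 20 °C; aq. NaHCO3/Na2S2O3 wash; then DBU (2.5 equiv), MeCN, 20 °C
Reagents that add atoms: none
Why: Dess–Martin oxidation then base-mediated intramolecular Michael addition, in which the tether on C-2 of 16 (cis to CO2H) can reach the planar enone β-carbon only from its own face, giving the cis ring fusion and the quaternary C-4a with its methyl cis to 8a-H, while C-5 (α to the new C-6 ketone) equilibrates under DBU, and is protonated axially, to the epimer with the side chain equatorial on ring B (5-H cis to the 4a-methyl, as in the target).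

**Step 8**
Reactants: 17 (1R,4aS,5S,8aS)-5-[(3E)-5-methoxy-3-methyl-5-oxopent-3-en-1-yl]-1,4a-dimethyl-3,6-dioxodecahydronaphthalene-1-carboxylic acid
Product: 18 (1R,3S,4aS,5S,8aS)-3-hydroxy-5-[(3E)-5-methoxy-3-methyl-5-oxopent-3-en-1-yl]-1,4a-dimethyl-6-oxodecahydronaphthalene-1-carboxylic acid
Conditions: LiBH(s-Bu)3 (L-Selectride, 2.1 equiv), THF, −78 °C; aq. HCl work-up at −78 → 0 °C
Reagents that add atoms: none
Why: Chemo- and stereoselective hydride reduction: the C-3 ketone is attacked along the equatorial trajectory from the face opposite the syn-axial 1- and 4a-methyl groups, giving the axial 3-OH cis to both methyls (3S), while the C-6 ketone, α-branched and next to the quaternary C-4a, reacts far more slowly with the bulky borohydride at −78 °C.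

**Step 9**
Reactants: 18 (1R,3S,4aS,5S,8aS)-3-hydroxy-5-[(3E)-5-methoxy-3-methyl-5-oxopent-3-en-1-yl]-1,4a-dimethyl-6-oxodecahydronaphthalene-1-carboxylic acid
Product: 19 (1R,3S,4aR,5R,8aS)-3-hydroxy-5-[(3E)-5-methoxy-3-methyl-5-oxopent-3-en-1-yl]-1,4a-dimethyl-6-methylidenedecahydronaphthalene-1-carboxylic acid
Conditions: Zn, CH2Br2, TiCl4, THF (reagent pre-formed and aged at 5 °C); 18, CH2Cl2, 20 °C
Reagents that add atoms: dibromomethane (BrCBr)
Why: Lombardo methylenation: the non-basic Zn/CH2Br2/TiCl4 reagent converts the hindered, enolisable C-6 ketone into the exocyclic methylidene without epimerising C-5 and tolerates the hydroxyl, the carboxylic acid and the ester.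

**Step 10**
Reactants: 19 (1R,3S,4aR,5R,8aS)-3-hydroxy-5-[(3E)-5-methoxy-3-methyl-5-oxopent-3-en-1-yl]-1,4a-dimethyl-6-methylidenedecahydronaphthalene-1-carboxylic acid
Product: 20 (1R,3S,4aR,5R,8aS)-5-[(3E)-4-carboxy-3-methylbut-3-en-1-yl]-3-hydroxy-1,4a-dimethyl-6-methylidenedecahydronaphthalene-1-carboxylic acid
Conditions: LiOH, THF/MeOH/H2O, 20 °C; then aq. HCl to pH 3
Reagents that add atoms: lithium hydroxide ([Li+].[OH-])
Why: Saponification of the unhindered conjugated methyl ester (the tertiary acid is already free); the alkenes and all five stereocentres are stable to LiOH at room temperature.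

**Compound list**
1 | 3,5-dimethoxybenzoic acid | COc1cc(cc(OC)c1)C(=O)O | starting material
2 | dilithium (3,5-dimethoxycyclohexa-2,5-dien-1-ylidene)methanediolate | COC1=CC(=C([O-])[O-])C=C(OC)C1.[Li+].[Li+] | intermediate
3 | 3,5-dimethoxy-1-methylcyclohexa-2,5-diene-1-carboxylic acid | COC1=CC(C)(C(=O)O)C=C(OC)C1 | intermediate
4 | acrolein (prop-2-enal) | C=CC=O | starting material
5 | (1R,6R)-3-methoxy-1-methyl-5-oxo-6-(3-oxopropyl)cyclohex-2-ene-1-carboxylic acid | COC1=C[C@@](C)(C(=O)O)[C@@H](CCC=O)C(=O)C1 | intermediate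
6 | (1R,2R)-5-methoxy-1-methyl-3-oxo-2-(3-oxopropyl)cyclohex-4-ene-1-carboxylic acid | COC1=CC(=O)[C@H](CCC=O)[C@](C)(C(=O)O)C1 | intermediate
7 | (1R,2R)-2-(3,3-dimethoxypropyl)-5-methoxy-1-methyl-3-oxocyclohex-4-ene-1-carboxylic acid | COC1=CC(=O)[C@H](CCC(OC)OC)[C@](C)(C(=O)O)C1 | intermediate
8 | (1R,2R)-2-(3,3-dimethoxypropyl)-3-hydroxy-5-methoxy-1,3-dimethylcyclohex-4-ene-1-carboxylic acid (C-3 epimers) | COC1=CC(C)(O)[C@H](CCC(OC)OC)[C@](C)(C(=O)O)C1 | intermediate
9 | (1R,2S)-1,3-dimethyl-5-oxo-2-(3-oxopropyl)cyclohex-3-ene-1-carboxylic acid | CC1=CC(=O)C[C@@](C)(C(=O)O)[C@H]1CCC=O | intermediate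
10 | 5-chloropent-1-yne | ClCCCC#C | starting material
11 | [(1E)-5-chloro-2-methylpent-1-en-1-yl]dimethylaluminium | ClCCC/C(C)=C/[Al](C)C | intermediate
12 | methyl (2E)-6-chloro-3-methylhex-2-enoate | ClCCC/C(C)=C/C(=O)OC | intermediate
13 | methyl (2E)-6-iodo-3-methylhex-2-enoate | ICCC/C(C)=C/C(=O)OC | intermediate
14 | [(4E)-6-methoxy-4-methyl-6-oxohex-4-en-1-yl]zinc iodide | I[Zn]CCC/C(C)=C/C(=O)OC | intermediate
15 | (1R,2S)-2-[(7E)-3-hydroxy-9-methoxy-7-methyl-9-oxonon-7-en-1-yl]-1,3-dimethyl-5-oxocyclohex-3-ene-1-carboxylic acid | CC1=CC(=O)C[C@@](C)(C(=O)O)[C@H]1CCC(O)CCC/C(C)=C/C(=O)OC | intermediate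
16 | (1R,2S)-2-[(7E)-9-methoxy-7-methyl-3,9-dioxonon-7-en-1-yl]-1,3-dimethyl-5-oxocyclohex-3-ene-1-carboxylic acid | CC1=CC(=O)C[C@@](C)(C(=O)O)[C@H]1CCC(=O)CCC/C(C)=C/C(=O)OC | intermediate
17 | (1R,4aS,5S,8aS)-5-[(3E)-5-methoxy-3-methyl-5-oxopent-3-en-1-yl]-1,4a-dimethyl-3,6-dioxodecahydronaphthalene-1-carboxylic acid | O=C1CC[C@H]2[C@](C)(CC(=O)C[C@@]2(C)C(=O)O)[C@@H]1CC/C(C)=C/C(=O)OC | intermediate
18 | (1R,3S,4aS,5S,8aS)-3-hydroxy-5-[(3E)-5-methoxy-3-methyl-5-oxopent-3-en-1-yl]-1,4a-dimethyl-6-oxodecahydronaphthalene-1-carboxylic acid | O=C1CC[C@H]2[C@](C)(C[C@H](O)C[C@@]2(C)C(=O)O)[C@@H]1CC/C(C)=C/C(=O)OC | intermediate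
19 | (1R,3S,4aR,5R,8aS)-3-hydroxy-5-[(3E)-5-methoxy-3-methyl-5-oxopent-3-en-1-yl]-1,4a-dimethyl-6-methylidenedecahydronaphthalene-1-carboxylic acid | C=C1CC[C@H]2[C@](C)(C[C@H](O)C[C@@]2(C)C(=O)O)[C@@H]1CC/C(C)=C/C(=O)OC | intermediate
20 | (1R,3S,4aR,5R,8aS)-5-[(3E)-4-carboxy-3-methylbut-3-en-1-yl]-3-hydroxy-1,4a-dimethyl-6-methylidenedecahydronaphthalene-1-carboxylic acid | C=C1CC[C@H]2[C@](C)(C[C@H](O)C[C@@]2(C)C(=O)O)[C@@H]1CC/C(C)=C/C(=O)O | target

**Step count**
Total: 10 steps. Longest linear sequence: 8 steps (1, 2, 3, 6, 7, 8, 9, 10); steps 4 and 5 make the side chain.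

**Three steps most likely to fail**

Step 2 (the proposed new desymmetrisation). Enantiotopic-group selection, the cis delivery by the carboxylate, and over-reaction of the second enol ether are all untested. The fallback uses known chemistry and sets out from 3. Mild hydrolysis of one enol ether (oxalic acid, wet THF, 0 °C, then Et3N) gives the racemic vinylogous ester F1. Its dianion (LDA, THF/DMPU, −78 °C) is alkylated at the α′-methylene (Stork–Danheiser alkylation) with 3-bromo-1,1-dimethoxypropane. This gives 7 as a racemate, that is together with its enantiomer F2, and the C-2 epimer F3, which is removed by chromatography. Classical resolution by crystallisation of the 1-phenylethylammonium salt F4 (made with the amine enantiomer that delivers the 1R,2R acid in the crystals) and acidification returns to the route at 7.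

Step 7 (ring B closure). The base could epimerise C-2 of 16 by γ-deprotonation of the enone, the Michael addition could reverse towards the more stable trans-fused isomer, and the C-5 equilibrium ratio is only estimated to favour the target epimer. The fallback sets out from 16, isolated after the oxidation. Pyrrolidine with AcOH in MeCN at 40 °C converts the side-chain ketone into the pyrrolidine enamine F5. This cyclises as a neutral Stork enamine Michael addition through the same cis-selective geometry, with no enolate present. Hydrolysis with aqueous AcOH returns to the route at 17, and C-5 can then be equilibrated separately with a catalytic amount of DBU.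

Step 8 (reduction of one of two ketones). The preference for C-3 over C-6 rests on sterics alone. The fallback sets out from 17. Kinetic deprotonation at the unhindered C-7 methylene (LDA, 2.2 equiv, TMSCl, THF, −78 °C; both α-methylenes of the C-3 ketone are neopentylic) masks the C-6 ketone as the trimethylsilyl enol ether, trimethylsilyl ester F6. LiBH(s-Bu)3 then has only the C-3 ketone to reduce, and dilute HCl work-up removes both silyl groups, returning to the route at 18.

**Further compounds**
F1 | step 2 | racemic 5-methoxy-1-methyl-3-oxocyclohex-4-ene-1-carboxylic acid | COC1=CC(=O)CC(C)(C(=O)O)C1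
F2 | step 2 | (1S,2S)-2-(3,3-dimethoxypropyl)-5-methoxy-1-methyl-3-oxocyclohex-4-ene-1-carboxylic acid | COC1=CC(=O)[C@@H](CCC(OC)OC)[C@@](C)(C(=O)O)C1
F3 | step 2 | (1R*,2S*)-2-(3,3-dimethoxypropyl)-5-methoxy-1-methyl-3-oxocyclohex-4-ene-1-carboxylic acid (racemic C-2 epimer, one enantiomer drawn) | COC1=CC(=O)[C@@H](CCC(OC)OC)[C@](C)(C(=O)O)C1
F4 | step 2 | 1-phenylethylammonium (1R,2R)-2-(3,3-dimethoxypropyl)-5-methoxy-1-methyl-3-oxocyclohex-4-ene-1-carboxylate (one enantiomer of the cation, drawn without its configuration) | COC1=CC(=O)[C@H](CCC(OC)OC)[C@](C)(C(=O)[O-])C1.CC([NH3+])c1ccccc1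
F5 | step 7 | (1R,2S)-2-[(7E)-9-methoxy-7-methyl-9-oxo-3-(pyrrolidin-1-yl)nona-3,7-dien-1-yl]-1,3-dimethyl-5-oxocyclohex-3-ene-1-carboxylic acid | CC1=CC(=O)C[C@@](C)(C(=O)O)[C@H]1CCC(=CCC/C(C)=C/C(=O)OC)N1CCCC1
F6 | step 8 | trimethylsilyl ester of the 6-(trimethylsilyloxy)-6,7-ene derived from 17 | C[Si](C)(C)OC1=CC[C@H]2[C@](C)(CC(=O)C[C@@]2(C)C(=O)O[Si](C)(C)C)[C@@H]1CC/C(C)=C/C(=O)OC
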